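**Retrosynthetic overview**
- The target comes from its tetra-O-benzyl ether by one hydrogenolysis.
- Key disconnection: the bond between flavanone C2 and C5 of the dihydrobenzofuran, made by Rh(I)-catalysed asymmetric 1,4-addition of a dihydrobenzofuran-5-ylboronic acid to 5,7-bis(benzyloxy)chromone. Enabling feature: one oxidation level up, O1–C2–C3–C4(=O) of the flavanone is the C2=C3–C4=O vinylogous ester of a γ-pyranone ring, whose C2 is a flat, prochiral β-carbon; the partner carbon (benzofuran C5, para to ring O1) has two C–H neighbours and carries boron without hindrance.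
- Dihydrofuran ring: Rh(II)-carbenoid 1,5-C–H insertion of an aryl diazoacetate (forms C2–C3, sets C2), then C3 epimerisation to trans, ester to CH2OH, C5–Br to B(OH)2.
- Diazo ester: Pd-catalysed coupling of an aryl iodide with ethyl diazoacetate; the iodide comes from 2-(benzyloxy)phenol by para-bromination, ortho-iodination and Mitsunobu etherification.
- Ring order: dihydrofuran ring (step 5) and γ-pyranone ring (step 10, from phloroacetophenone) are built separately; the key step closes no ring and creates the flavanone stereocentre.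

Key step: step 11

Remark: the sense of induction of the two chiral catalysts (steps 5 and 11) is assigned by analogy with close substrate analogues; both ligands exist in either enantiomeric form, so the assignment only decides which antipode is used.

**Step 1**
Reactants: 1 2-(benzyloxy)phenol
Product: 2 2-(benzyloxy)-4-bromophenol
Conditions: NBS (1.0 equiv), DMF, 0 °C
Reagents that add atoms: N-bromosuccinimide, O=C1CCC(=O)N1Br
Why: Electrophilic aromatic bromination, in which the free OH is the dominant director and its open para position should be attacked in DMF.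

**Step 2**
Reactants: 2 2-(benzyloxy)-4-bromophenol
Product: 3 2-(benzyloxy)-4-bromo-6-iodophenol
Conditions: NIS (1.05 equiv), p-TsOH·H2O (10 mol %), MeCN, 0 °C to rt
Reagents that add atoms: N-iodosuccinimide, O=C1CCC(=O)N1I
Why: Electrophilic aromatic iodination; with the para position blocked, the only free ortho position of the phenol should be iodinated.

**Step 3**
Reactants: 3 2-(benzyloxy)-4-bromo-6-iodophenol; 4 [4-(benzyloxy)-3-methoxyphenyl]methanol
Product: 5 1-(benzyloxy)-2-{[4-(benzyloxy)-3-methoxyphenyl]methoxy}-5-bromo-3-iodobenzene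
Conditions: PPh3, DIAD, THF, 0 °C to rt
Reagents that add atoms: none
Why: Mitsunobu etherification of an acidic halophenol with a primary benzylic alcohol under neutral conditions, which avoids the labile p-alkoxybenzyl halide.

**Step 4**
Reactants: 5 aryl iodide; 6 ethyl diazoacetate (2 equiv)
Product: 7 ethyl 2-[3-(benzyloxy)-2-{[4-(benzyloxy)-3-methoxyphenyl]methoxy}-5-bromophenyl]-2-diazoacetate
Conditions: Pd(PPh3)4 (5 mol %), Et3N (2 equiv), n-Bu4NBr (1 equiv), MeCN, 25–40 °C
Reagents that add atoms: none
Why: Pd(0)-catalysed deprotonative cross-coupling of an aryl iodide with the C–H of a diazoacetate with retention of the diazo group; oxidative addition into C–I should be much faster than into C–Br at this temperature.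

**Step 5**
Reactants: 7 aryl diazoacetate
Product: 8 ethyl (2R,3S)-7-(benzyloxy)-2-[4-(benzyloxy)-3-methoxyphenyl]-5-bromo-2,3-dihydro-1-benzofuran-3-carboxylate (cis)
Conditions: Rh2(S-PTTL)4 (1 mol %), toluene, −78 °C
Reagents that add atoms: none
Why: Enantioselective intramolecular Rh(II)-carbenoid 1,5-C–H insertion into the electron-rich benzylic ether CH2 (the only C–H within reach of a five-membered transition state), in which the chiral carboxylate catalyst selects one enantiotopic benzylic hydrogen, sets C2 as R and should give the kinetic cis ester.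

**Step 6**
Reactants: 8 cis ester
Product: 9 ethyl (2R,3R)-7-(benzyloxy)-2-[4-(benzyloxy)-3-methoxyphenyl]-5-bromo-2,3-dihydro-1-benzofuran-3-carboxylate (trans)
Conditions: NaOEt (0.3 equiv), EtOH/THF, 0 °C to rt
Reagents that add atoms: none
Why: Base-mediated epimerisation through the ester enolate at C3, which should settle on the thermodynamically favoured trans isomer while C2 stays untouched.

**Step 7**
Reactants: 9 trans ester
Product: 10 [(2R,3S)-7-(benzyloxy)-2-[4-(benzyloxy)-3-methoxyphenyl]-5-bromo-2,3-dihydro-1-benzofuran-3-yl]methanol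
Conditions: DIBAL-H (3 equiv), CH2Cl2, −78 to 0 °C; Rochelle salt work-up
Reagents that add atoms: none
Why: Hydride reduction of the ester to the primary alcohol, which leaves the aryl bromide and benzyl ethers intact and removes the epimerisable position.

**Step 8**
Reactants: 10 bromo alcohol
Product: 11 [(2R,3S)-7-(benzyloxy)-2-[4-(benzyloxy)-3-methoxyphenyl]-3-(hydroxymethyl)-2,3-dihydro-1-benzofuran-5-yl]boronic acid
Conditions: B2(OH)4 (3 equiv), XPhos Pd G2 (2 mol %), XPhos (4 mol %), KOAc (3 equiv), EtOH, 80 °C
Reagents that add atoms: tetrahydroxydiboron, OB(O)B(O)O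
Why: Miyaura borylation with tetrahydroxydiboron, which tolerates the free alcohol and should deliver the boronic acid directly at the unhindered C5.

**Step 9**
Reactants: 12 1-(2,4,6-trihydroxyphenyl)ethan-1-one
Product: 13 1-[2,4-bis(benzyloxy)-6-hydroxyphenyl]ethan-1-one
Conditions: BnBr (2.05 equiv), K2CO3 (2.2 equiv), DMF, rt
Reagents that add atoms: benzyl bromide, BrCc1ccccc1
Why: Williamson etherification in which one ortho OH, hydrogen-bonded to the acetyl carbonyl, is the least nucleophilic and should stay free.

**Step 10**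
Reactants: 13 dibenzyl acetophenone
Product: 15 5,7-bis(benzyloxy)-4H-chromen-4-one, via enaminone 14 (not isolated)
Conditions: DMF-DMA, toluene, 95 °C; then conc. HCl, CH2Cl2, 40 °C
Reagents that add atoms: N,N-dimethylformamide dimethyl acetal, COC(OC)N(C)C
Why: Enaminone condensation followed by acid-mediated O-cyclisation with loss of dimethylamine (addition–elimination), the standard chromone synthesis from 2-hydroxyacetophenones.

**Step 11**
Reactants: 11 boronic acid (limiting); 15 5,7-bis(benzyloxy)chromone (1.5 equiv)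
Product: 16 (2S)-5,7-bis(benzyloxy)-2-[(2R,3S)-7-(benzyloxy)-2-[4-(benzyloxy)-3-methoxyphenyl]-3-(hydroxymethyl)-2,3-dihydro-1-benzofuran-5-yl]-2,3-dihydro-4H-chromen-4-one
Conditions: [RhCl(C2H4)2]2 (2.5 mol %), (S)-MeO-F12-BIPHEP [(S)-6,6'-dimethoxy-2,2'-bis[bis(3,4,5-trifluorophenyl)phosphino]-1,1'-biphenyl] (5.5 mol %), aq KOH (5 mol %), toluene/H2O 10:1, 25 °C
Reagents that add atoms: none
Why: Hayashi–Miyaura-type Rh(I)-catalysed asymmetric 1,4-addition of an arylboronic acid to a chromone, a reaction class established for flavanones including 5,7-dioxygenated cases: B-to-Rh transmetalation at Rh–OH gives an aryl–Rh(I) species, the chromone C2=C3 bond coordinates and inserts (syn-carbometalation, aryl to C2), and the oxa-π-allyl rhodium enolate is protonated at C3 by water, returning Rh–OH. No ring is closed; the γ-pyranone and dihydrofuran rings are carried in intact. The only new stereocentre, flavanone C2, is set by the C2-symmetric (S)-bisphosphine, which exposes one enantioface of the planar C2=C3–C4=O unit to the aryl–Rh bond (the sense that turns cyclohexenone into (S)-3-arylcyclohexanone corresponds to 2S here), and the stereocentres of 11 sit beyond the aromatic ring and should not override the catalyst. The step needs 1,4- over 1,2-addition, no second arylation of the product ketone and no retro-oxa-Michael opening or epimerisation of the product; the 5-benzyloxy group shields C4=O, the electron-poor ligand speeds insertion at room temperature, and only a catalytic trace of base is present in a two-phase medium. Boron sits on a carbon flanked by two C–H positions, so transmetalation is unhindered, and the inexpensive chromone is used in excess to outrun protodeboronation.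

**Step 12**
Reactants: 16 tetrabenzyl ether
Product: 17 Silyhermin B, (2S)-5,7-dihydroxy-2-[(2R,3S)-7-hydroxy-2-(4-hydroxy-3-methoxyphenyl)-3-(hydroxymethyl)-2,3-dihydro-1-benzofuran-5-yl]-2,3-dihydro-4H-chromen-4-one
Conditions: H2 (1 atm), 10% Pd/C, EtOAc/MeOH 1:1, rt, stopped once the benzyl ethers are consumed
Reagents that add atoms: none
Why: Catalytic hydrogenolysis of four phenolic benzyl ethers under neutral conditions, which should be faster than cleavage of the cyclic benzylic C–O bonds and leaves the base- and acid-sensitive flavanone C2 centre unchanged.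

**Compound list**
1 | 2-(benzyloxy)phenol | Oc1ccccc1OCc1ccccc1 | starting material
2 | 2-(benzyloxy)-4-bromophenol | Oc1ccc(Br)cc1OCc1ccccc1 | intermediate
3 | 2-(benzyloxy)-4-bromo-6-iodophenol | Oc1c(I)cc(Br)cc1OCc1ccccc1 | intermediate
4 | [4-(benzyloxy)-3-methoxyphenyl]methanol | COc1cc(CO)ccc1OCc1ccccc1 | starting material
5 | 1-(benzyloxy)-2-{[4-(benzyloxy)-3-methoxyphenyl]methoxy}-5-bromo-3-iodobenzene | COc1cc(COc2c(I)cc(Br)cc2OCc2ccccc2)ccc1OCc1ccccc1 | intermediate
6 | ethyl diazoacetate | CCOC(=O)C=[N+]=[N-] | starting material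
7 | ethyl 2-[3-(benzyloxy)-2-{[4-(benzyloxy)-3-methoxyphenyl]methoxy}-5-bromophenyl]-2-diazoacetate | CCOC(=O)C(=[N+]=[N-])c1cc(Br)cc(OCc2ccccc2)c1OCc1ccc(OCc2ccccc2)c(OC)c1 | intermediate
8 | ethyl (2R,3S)-7-(benzyloxy)-2-[4-(benzyloxy)-3-methoxyphenyl]-5-bromo-2,3-dihydro-1-benzofuran-3-carboxylate (cis) | COc1cc([C@@H]2Oc3c(OCc4ccccc4)cc(Br)cc3[C@@H]2C(=O)OCC)ccc1OCc1ccccc1 | intermediate
9 | ethyl (2R,3R)-7-(benzyloxy)-2-[4-(benzyloxy)-3-methoxyphenyl]-5-bromo-2,3-dihydro-1-benzofuran-3-carboxylate (trans) | COc1cc([C@@H]2Oc3c(OCc4ccccc4)cc(Br)cc3[C@H]2C(=O)OCC)ccc1OCc1ccccc1 | intermediate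
10 | [(2R,3S)-7-(benzyloxy)-2-[4-(benzyloxy)-3-methoxyphenyl]-5-bromo-2,3-dihydro-1-benzofuran-3-yl]methanol | COc1cc([C@@H]2Oc3c(OCc4ccccc4)cc(Br)cc3[C@H]2CO)ccc1OCc1ccccc1 | intermediate
11 | [(2R,3S)-7-(benzyloxy)-2-[4-(benzyloxy)-3-methoxyphenyl]-3-(hydroxymethyl)-2,3-dihydro-1-benzofuran-5-yl]boronic acid | COc1cc([C@@H]2Oc3c(OCc4ccccc4)cc(B(O)O)cc3[C@H]2CO)ccc1OCc1ccccc1 | intermediate
12 | 1-(2,4,6-trihydroxyphenyl)ethan-1-one | CC(=O)c1c(O)cc(O)cc1O | starting material
13 | 1-[2,4-bis(benzyloxy)-6-hydroxyphenyl]ethan-1-one | CC(=O)c1c(O)cc(OCc2ccccc2)cc1OCc1ccccc1 | intermediate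
14 | (E)-1-[2,4-bis(benzyloxy)-6-hydroxyphenyl]-3-(dimethylamino)prop-2-en-1-one | CN(C)/C=C/C(=O)c1c(O)cc(OCc2ccccc2)cc1OCc1ccccc1 | intermediate
15 | 5,7-bis(benzyloxy)-4H-chromen-4-one | O=c1ccoc2cc(OCc3ccccc3)cc(OCc3ccccc3)c12 | intermediate
16 | (2S)-5,7-bis(benzyloxy)-2-[(2R,3S)-7-(benzyloxy)-2-[4-(benzyloxy)-3-methoxyphenyl]-3-(hydroxymethyl)-2,3-dihydro-1-benzofuran-5-yl]-2,3-dihydro-4H-chromen-4-one | COc1cc([C@@H]2Oc3c(OCc4ccccc4)cc([C@@H]4CC(=O)c5c(OCc6ccccc6)cc(OCc6ccccc6)cc5O4)cc3[C@H]2CO)ccc1OCc1ccccc1 | intermediate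
17 | Silyhermin B | COc1cc([C@@H]2Oc3c(O)cc([C@@H]4CC(=O)c5c(O)cc(O)cc5O4)cc3[C@H]2CO)ccc1O | target

**Step count and risks**
Total steps: 12. Longest linear sequence: 10 (steps 1–8, 11, 12); the chromone arm (steps 9–10) joins at step 11.

Steps most likely to fail:

1. Step 11. The electron-rich 5,7-dialkoxychromone may undergo carbometalation too slowly, so that protodeboronation of the electron-rich boronic acid wins, or the product may lose C2 integrity by base-induced retro-oxa-Michael opening. The fallback sets out from bromide 10 and returns at 16 by the classical chalcone route. Bromine–lithium exchange on 10 (n-BuLi, 2.2 equiv, THF, −78 °C; the first equivalent deprotonates the alcohol) and DMF quench should give the 5-carbaldehyde F1. Claisen–Schmidt condensation of F1 with acetophenone 13 (KOH, EtOH, rt) should give the 2'-hydroxychalcone F2. Oxa-Michael cyclisation of F2 (NaOAc, EtOH, reflux) should give 16 together with its (2R)-epimer F3; the two are diastereomers and separable by chromatography, and F3 can be re-equilibrated under the same conditions.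

2. Step 5. The chiral Rh(II) carboxylate may discriminate poorly between the enantiotopic benzylic hydrogens, since the benzyloxy group flanking the reacting ether can disturb the reactive conformation, leaving 9 with insufficient enantiomeric purity after step 6. The fallback sets out from 9 and returns at 10 by classical resolution. Saponification of 9 (LiOH, THF/H2O) should give the trans carboxylic acid F4. Crystallisation of its 1-phenylethylammonium salt F5 should upgrade the enantiomeric purity; which antipode of the amine gives the less soluble salt has to be found by trial. Acidification of the salt and reduction of the acid with BH3·THF should then give 10.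

3. Step 4. The diazo compound may decompose at palladium (carbene formation and dimerisation), or coupling at the hindered ortho-alkoxy iodide may be slow enough to erode I/Br chemoselectivity. The fallback sets out from 5 and returns at 7 in two steps. Negishi-type coupling of 5 with the Reformatsky reagent BrZnCH2CO2Et (Pd(PPh3)4, THF/DMF, rt) should give the ethyl arylacetate F6. Regitz diazo transfer onto F6 (p-acetamidobenzenesulfonyl azide, DBU, MeCN) should then give 7.

**Further compounds**
F1 | step 11 | (2R,3S)-7-(benzyloxy)-2-[4-(benzyloxy)-3-methoxyphenyl]-3-(hydroxymethyl)-2,3-dihydro-1-benzofuran-5-carbaldehyde | COc1cc([C@@H]2Oc3c(OCc4ccccc4)cc(C=O)cc3[C@H]2CO)ccc1OCc1ccccc1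
F2 | step 11 | (E)-1-[2,4-bis(benzyloxy)-6-hydroxyphenyl]-3-[(2R,3S)-7-(benzyloxy)-2-[4-(benzyloxy)-3-methoxyphenyl]-3-(hydroxymethyl)-2,3-dihydro-1-benzofuran-5-yl]prop-2-en-1-one | COc1cc([C@@H]2Oc3c(OCc4ccccc4)cc(/C=C/C(=O)c4c(O)cc(OCc5ccccc5)cc4OCc4ccccc4)cc3[C@H]2CO)ccc1OCc1ccccc1
F3 | step 11 | (2R)-5,7-bis(benzyloxy)-2-[(2R,3S)-7-(benzyloxy)-2-[4-(benzyloxy)-3-methoxyphenyl]-3-(hydroxymethyl)-2,3-dihydro-1-benzofuran-5-yl]-2,3-dihydro-4H-chromen-4-one | COc1cc([C@@H]2Oc3c(OCc4ccccc4)cc([C@H]4CC(=O)c5c(OCc6ccccc6)cc(OCc6ccccc6)cc5O4)cc3[C@H]2CO)ccc1OCc1ccccc1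
F4 | step 5 | (2R,3R)-7-(benzyloxy)-2-[4-(benzyloxy)-3-methoxyphenyl]-5-bromo-2,3-dihydro-1-benzofuran-3-carboxylic acid | COc1cc([C@@H]2Oc3c(OCc4ccccc4)cc(Br)cc3[C@H]2C(=O)O)ccc1OCc1ccccc1
F5 | step 5 | 1-phenylethylammonium (2R,3R)-7-(benzyloxy)-2-[4-(benzyloxy)-3-methoxyphenyl]-5-bromo-2,3-dihydro-1-benzofuran-3-carboxylate (one antipode of the amine, its configuration not encoded in the SMILES) | COc1cc([C@@H]2Oc3c(OCc4ccccc4)cc(Br)cc3[C@H]2C(=O)[O-])ccc1OCc1ccccc1.CC([NH3+])c1ccccc1
F6 | step 4 | ethyl 2-[3-(benzyloxy)-2-{[4-(benzyloxy)-3-methoxyphenyl]methoxy}-5-bromophenyl]acetate | CCOC(=O)Cc1cc(Br)cc(OCc2ccccc2)c1OCc1ccc(OCc2ccccc2)c(OC)c1
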